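**Retrosynthetic overview**
- The lactone ring is closed last: the O2–C1 bond forms from the C3 hydroxyl and a methyl ester on C7a, once the arene is complete.
- The strategy rests on the benzene ring C3a–C4–C5–C6–C7–C7a: the oxygen-bearing C5 lies between the unsubstituted C4 and C6, so C5 with its oxygen is taken as one molecule of CO. Cutting C4–C5 and C5–C6 leaves a 3-acetoxy-1,4-enyne, C6≡C7–C7a(OAc)(CO2Me)–C3a(=C4H2)–C3, whose acetoxy group moves from C7a to C7 during the ring closure.
- The enyne comes from ethynyl Grignard addition to an α-keto ester (C7–C7a), itself made by acylating a 2-lithioallyl ether with dimethyl oxalate (C7a–C3a).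
- The C3 stereocentre is set by CBS reduction of a 2-bromo enone, built from acrolein and a C13 ketal Grignard reagent (ethyl acetoacetate plus 1,11-dibromoundecane).
- Ring order: benzene ring (step 11), then lactone ring (step 13).

Key step: step 11

Remark: phthalide numbering (C1 carbonyl, O2, C3, C3a, C4–C7, C7a) is used throughout. The C3 oxygen is carried as a methoxymethyl ether, because a 2-lithioallyl silyl ether can suffer O→C silyl migration and because the acetal can be removed with the ketal in the last step.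

**Route**

Step 1
Reactants: 1 ethyl acetoacetate; 2 1,11-dibromoundecane (3 equiv, excess recovered)
Product: 3 ethyl 2-acetyl-13-bromotridecanoate (racemic)
Conditions: NaOEt, EtOH, reflux
Reagents that add atoms: none
Why: Acetoacetic ester alkylation (SN2 of the sodium enolate on a primary bromide); the excess of 2 should hold back substitution at both chain ends.

Step 2
Reactants: 3 ethyl 2-acetyl-13-bromotridecanoate
Product: 5 14-bromotetradecan-2-one, via keto acid 4 (not isolated)
Conditions: 48% aq. HBr, AcOH, 100 °C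
Reagents that add atoms: none
Why: Acid hydrolysis of the β-keto ester and decarboxylation of the β-keto acid (ketonic cleavage of the acetoacetic ester synthesis); the HBr medium returns any solvolysed chain end to the bromide.

Step 3
Reactants: 5 14-bromotetradecan-2-one
Product: 6 2-(12-bromododecyl)-2-methyl-1,3-dioxolane
Conditions: ethylene glycol, p-TsOH (cat.), toluene, reflux, Dean–Stark
Reagents that add atoms: ethylene glycol, OCCO
Why: Acid-catalysed ketalisation driven by azeotropic removal of water; the dioxolane masks the methyl ketone against the organometallic steps that follow.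

Step 4
Reactants: 6 2-(12-bromododecyl)-2-methyl-1,3-dioxolane; 7 acrolein
Product: 9 15-(2-methyl-1,3-dioxolan-2-yl)pentadec-1-en-3-ol (racemic), via Grignard reagent 8 (not isolated)
Conditions: Mg turnings, THF, 40 °C; then acrolein, −78 → 0 °C; aq. NH4Cl work-up
Reagents that add atoms: none
Why: Grignard formation from the primary bromide and 1,2-addition to acrolein, which alkylmagnesium halides attack at the carbonyl carbon at low temperature; the racemic carbinol centre is erased in step 5.

Step 5
Reactants: 9 15-(2-methyl-1,3-dioxolan-2-yl)pentadec-1-en-3-ol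
Product: 10 15-(2-methyl-1,3-dioxolan-2-yl)pentadec-1-en-3-one
Conditions: Dess–Martin periodinane, NaHCO3, CH2Cl2, 0 °C → rt; used at once
Reagents that add atoms: none
Why: Dess–Martin oxidation of a secondary allylic alcohol under bicarbonate buffer, neutral enough for the ketal and mild enough for the polymerisable vinyl ketone.

Step 6
Reactants: 10 15-(2-methyl-1,3-dioxolan-2-yl)pentadec-1-en-3-one
Product: 12 2-bromo-15-(2-methyl-1,3-dioxolan-2-yl)pentadec-1-en-3-one, via dibromo ketone 11 (not isolated)
Conditions: Br2, CH2Cl2, −78 °C; then Et3N, −78 → 0 °C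
Reagents that add atoms: bromine, BrBr
Why: Bromine addition to the enone C=C and E1cB loss of HBr from the α,β-dibromo ketone give the 2-bromo enone; the α-bromine makes the vinyl side the clearly larger ketone substituent for step 7 and is the handle for step 9.

Step 7
Reactants: 12 2-bromo-15-(2-methyl-1,3-dioxolan-2-yl)pentadec-1-en-3-one
Product: 13 (3S)-2-bromo-15-(2-methyl-1,3-dioxolan-2-yl)pentadec-1-en-3-ol
Conditions: (R)-Me-CBS [(3aR)-1-methyl-3,3-diphenyltetrahydro-1H,3H-pyrrolo[1,2-c][1,3,2]oxazaborole] (0.2 equiv), catecholborane (1.5 equiv), toluene, −78 °C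
Reagents that add atoms: none
Why: Corey–Bakshi–Shibata reduction: the ketone binds the oxazaborolidine boron with the larger 1-bromovinyl group turned away, and hydride comes from the coordinated borane to one face; with the (R)-catalyst this should give the (3S)-alcohol, the sense known for acetophenone-type ketones with bromovinyl in the place of phenyl.

Step 8
Reactants: 13 (3S)-2-bromo-15-(2-methyl-1,3-dioxolan-2-yl)pentadec-1-en-3-ol
Product: 14 (3S)-2-bromo-3-(methoxymethoxy)-15-(2-methyl-1,3-dioxolan-2-yl)pentadec-1-ene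
Conditions: MOMCl, iPr2NEt, CH2Cl2, 0 °C → rt
Reagents that add atoms: chloromethyl methyl ether, COCCl
Why: O-alkylation of the secondary alcohol by the chloromethyl ether under amine base (MOM protection); the stereocentre is not touched.

Step 9
Reactants: 14 (3S)-2-bromo-3-(methoxymethoxy)-15-(2-methyl-1,3-dioxolan-2-yl)pentadec-1-ene; 15 dimethyl oxalate (3 equiv)
Product: 17 methyl (4S)-4-(methoxymethoxy)-3-methylidene-16-(2-methyl-1,3-dioxolan-2-yl)-2-oxohexadecanoate, via vinyllithium 16 (not isolated)
Conditions: t-BuLi (2.1 equiv), Et2O, −78 °C; then cannula transfer into dimethyl oxalate, THF, −78 °C; AcOH quench at −78 °C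
Reagents that add atoms: none
Why: Bromine–lithium exchange at the sp2 carbon then acylation by dimethyl oxalate, whose tetrahedral adduct persists at −78 °C so that the α-keto ester appears only on quench; inverse addition to excess oxalate should hold back double addition.

Step 10
Reactants: 17 methyl (4S)-4-(methoxymethoxy)-3-methylidene-16-(2-methyl-1,3-dioxolan-2-yl)-2-oxohexadecanoate
Product: 19 methyl (2RS,4S)-2-acetoxy-2-ethynyl-4-(methoxymethoxy)-3-methylidene-16-(2-methyl-1,3-dioxolan-2-yl)hexadecanoate, via magnesium alkoxide 18 (not isolated)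
Conditions: HC≡CMgBr (1.3 equiv), THF, −78 °C; then Ac2O (3 equiv), DMAP (0.1 equiv), −78 °C → rt
Reagents that add atoms: ethynylmagnesium bromide, C#C[Mg]Br; acetic anhydride, CC(=O)OC(C)=O
Why: Alkynyl Grignard 1,2-addition to the ketone, the more electrophilic of the two vicinal carbonyls, and O-acetylation of the magnesium alkoxide in the same flask; the quaternary centre forms without control and both epimers are carried on, since this carbon becomes sp2 in step 11.

Step 11
Reactants: 19 methyl (2RS,4S)-2-acetoxy-2-ethynyl-4-(methoxymethoxy)-3-methylidene-16-(2-methyl-1,3-dioxolan-2-yl)hexadecanoate; 20 carbon monoxide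
Product: 21 methyl 2-acetoxy-4-hydroxy-6-[(1S)-1-(methoxymethoxy)-13-(2-methyl-1,3-dioxolan-2-yl)tridecyl]benzoate
Conditions: [RhCl(CO)2]2 (5 mol%), CO (80 atm), CH2Cl2, 80 °C, autoclave
Reagents that add atoms: none
Why: Monovalent rhodium binds the terminal alkyne, the acetate carbonyl attacks the internal alkyne carbon (5-exo) and the C7a–O bond opens, so the acetoxy group moves from C7a to C7 and a rhodium vinylcarbene stands at C6; CO inserts to a dienylketene (C5–C6), 6π-electrocyclisation joins the ketene carbon to the methylene carbon C4 (C4–C5), and the cyclohexadienone tautomerises to the phenol. The closest known reaction is the rhodium-catalysed [5+1] carbonylative benzannulation of 3-acyloxy-1,4-enynes to resorcinol monoesters; the only extension is the ester on the carbinol carbon, which should be tolerated because no full cation is needed at C7a and the C7=C7a bond formed is an enol acetate conjugated to that ester. The benzene ring closes by 6π-electrocyclisation of the dienylketene (or by reductive elimination from the corresponding rhodacycle), five ring carbons coming from the enyne and one from CO. No stereocentre is formed: C3 lies outside the reacting system, and the two C7a epimers converge because C7a becomes an arene carbon. The step needs a 1,2- and not a 1,3-acyloxy shift, which the unsubstituted alkyne terminus secures by steering the acetate carbonyl to the internal carbon, and it needs CO uptake to outrun direct carbene–alkene cyclisation, which the CO pressure secures. It also needs the alkenyl arm cis to the carbene carbon across C7=C7a; the reversible shift should let the other isomer return and re-enter.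

Step 12
Reactants: 21 methyl 2-acetoxy-4-hydroxy-6-[(1S)-1-(methoxymethoxy)-13-(2-methyl-1,3-dioxolan-2-yl)tridecyl]benzoate
Product: 23 methyl 2,4-dimethoxy-6-[(1S)-1-(methoxymethoxy)-13-(2-methyl-1,3-dioxolan-2-yl)tridecyl]benzoate, via dihydroxybenzoate 22 (not isolated)
Conditions: K2CO3, MeOH, 0 °C → rt; evaporate; then MeI (excess), K2CO3, DMF, 40 °C
Reagents that add atoms: iodomethane, CI
Why: Base methanolysis of the aryl acetate (transesterification) then Williamson methylation of both phenoxides; the methyl ester is unchanged by methoxide exchange, and the acetal and ketal are stable to base.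

Step 13
Reactants: 23 methyl 2,4-dimethoxy-6-[(1S)-1-(methoxymethoxy)-13-(2-methyl-1,3-dioxolan-2-yl)tridecyl]benzoate
Product: 26 CJ-13,108 [(3S)-5,7-dimethoxy-3-(13-oxotetradecyl)-2-benzofuran-1(3H)-one], via keto MOM ether 24 (not isolated), via hydroxy keto ester 25 (not isolated)
Conditions: 6 M aq. HCl, THF, 50 °C
Reagents that add atoms: water, O
Why: Aqueous acid hydrolyses the dioxolane and the MOM acetal, and the freed C3 hydroxyl closes the five-membered lactone on the ortho methyl ester (acid-catalysed transesterification); C3 keeps its configuration because its C–O bond is never broken and a benzylic cation is disfavoured by the ortho carbonyl and the two meta methoxy groups.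

**Compound list**
1 | ethyl acetoacetate | CCOC(=O)CC(C)=O | starting material
2 | 1,11-dibromoundecane | BrCCCCCCCCCCCBr | starting material
3 | ethyl 2-acetyl-13-bromotridecanoate (racemic) | CCOC(=O)C(CCCCCCCCCCCBr)C(C)=O | intermediate
4 | 2-acetyl-13-bromotridecanoic acid (not isolated) | OC(=O)C(CCCCCCCCCCCBr)C(C)=O | intermediate
5 | 14-bromotetradecan-2-one | CC(=O)CCCCCCCCCCCCBr | intermediate
6 | 2-(12-bromododecyl)-2-methyl-1,3-dioxolane | CC1(CCCCCCCCCCCCBr)OCCO1 | intermediate
7 | acrolein | C=CC=O | starting material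
8 | [12-(2-methyl-1,3-dioxolan-2-yl)dodecyl]magnesium bromide (not isolated) | CC1(CCCCCCCCCCCC[Mg]Br)OCCO1 | intermediate
9 | 15-(2-methyl-1,3-dioxolan-2-yl)pentadec-1-en-3-ol (racemic) | C=CC(O)CCCCCCCCCCCCC1(C)OCCO1 | intermediate
10 | 15-(2-methyl-1,3-dioxolan-2-yl)pentadec-1-en-3-one | C=CC(=O)CCCCCCCCCCCCC1(C)OCCO1 | intermediate
11 | 1,2-dibromo-15-(2-methyl-1,3-dioxolan-2-yl)pentadecan-3-one (not isolated) | BrCC(Br)C(=O)CCCCCCCCCCCCC1(C)OCCO1 | intermediate
12 | 2-bromo-15-(2-methyl-1,3-dioxolan-2-yl)pentadec-1-en-3-one | C=C(Br)C(=O)CCCCCCCCCCCCC1(C)OCCO1 | intermediate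
13 | (3S)-2-bromo-15-(2-methyl-1,3-dioxolan-2-yl)pentadec-1-en-3-ol | C=C(Br)[C@H](CCCCCCCCCCCCC1(C)OCCO1)O | intermediate
14 | (3S)-2-bromo-3-(methoxymethoxy)-15-(2-methyl-1,3-dioxolan-2-yl)pentadec-1-ene | C=C(Br)[C@H](CCCCCCCCCCCCC1(C)OCCO1)OCOC | intermediate
15 | dimethyl oxalate | COC(=O)C(=O)OC | starting material
16 | (3S)-2-lithio-3-(methoxymethoxy)-15-(2-methyl-1,3-dioxolan-2-yl)pentadec-1-ene (not isolated) | C=C([Li])[C@H](CCCCCCCCCCCCC1(C)OCCO1)OCOC | intermediate
17 | methyl (4S)-4-(methoxymethoxy)-3-methylidene-16-(2-methyl-1,3-dioxolan-2-yl)-2-oxohexadecanoate | C=C([C@H](CCCCCCCCCCCCC1(C)OCCO1)OCOC)C(=O)C(=O)OC | intermediate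
18 | bromomagnesium alkoxide of methyl (4S)-2-ethynyl-2-hydroxy-4-(methoxymethoxy)-3-methylidene-16-(2-methyl-1,3-dioxolan-2-yl)hexadecanoate, both C2 epimers (not isolated) | C=C([C@H](CCCCCCCCCCCCC1(C)OCCO1)OCOC)C(O[Mg]Br)(C(=O)OC)C#C | intermediate
19 | methyl (2RS,4S)-2-acetoxy-2-ethynyl-4-(methoxymethoxy)-3-methylidene-16-(2-methyl-1,3-dioxolan-2-yl)hexadecanoate | C=C([C@H](CCCCCCCCCCCCC1(C)OCCO1)OCOC)C(OC(C)=O)(C(=O)OC)C#C | intermediate
20 | carbon monoxide | [C-]#[O+] | starting material
21 | methyl 2-acetoxy-4-hydroxy-6-[(1S)-1-(methoxymethoxy)-13-(2-methyl-1,3-dioxolan-2-yl)tridecyl]benzoate | COC(=O)c1c(OC(C)=O)cc(O)cc1[C@H](CCCCCCCCCCCCC2(C)OCCO2)OCOC | intermediate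
22 | methyl 2,4-dihydroxy-6-[(1S)-1-(methoxymethoxy)-13-(2-methyl-1,3-dioxolan-2-yl)tridecyl]benzoate (not isolated) | COC(=O)c1c(O)cc(O)cc1[C@H](CCCCCCCCCCCCC2(C)OCCO2)OCOC | intermediate
23 | methyl 2,4-dimethoxy-6-[(1S)-1-(methoxymethoxy)-13-(2-methyl-1,3-dioxolan-2-yl)tridecyl]benzoate | COC(=O)c1c(OC)cc(OC)cc1[C@H](CCCCCCCCCCCCC2(C)OCCO2)OCOC | intermediate
24 | methyl 2,4-dimethoxy-6-[(1S)-1-(methoxymethoxy)-14-oxopentadecyl]benzoate (not isolated) | COC(=O)c1c(OC)cc(OC)cc1[C@H](CCCCCCCCCCCCC(C)=O)OCOC | intermediate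
25 | methyl 6-[(1S)-1-hydroxy-14-oxopentadecyl]-2,4-dimethoxybenzoate (not isolated) | COC(=O)c1c(OC)cc(OC)cc1[C@H](CCCCCCCCCCCCC(C)=O)O | intermediate
26 | CJ-13,108, (3S)-5,7-dimethoxy-3-(13-oxotetradecyl)-2-benzofuran-1(3H)-one | COc1cc(OC)c2c(c1)[C@H](CCCCCCCCCCCCC(C)=O)OC2=O | target

**Step count and risk**
Total steps: 13. Longest linear sequence: 13 (steps 1–13, from 1 and 2).

Steps most likely to fail:

1. Step 11. The acetoxy group may fail to leave the ester-bearing carbon, it may migrate to the alkyne terminus (1,3-shift to an allenyl acetate), or the carbene may close on the alkene before CO is taken up. The fallback buys the arene instead of building it; it sets out from bromide 6, through Grignard reagent 8, and comes back at target 26. Reagent 8 is added to 3,5-dimethoxybenzaldehyde (THF, −78 → 0 °C) to give racemic 1-(3,5-dimethoxyphenyl)-13-(2-methyl-1,3-dioxolan-2-yl)tridecan-1-ol F1. Dess–Martin oxidation gives 1-(3,5-dimethoxyphenyl)-13-(2-methyl-1,3-dioxolan-2-yl)tridecan-1-one F2. CBS reduction with the (R)-catalyst and BH3·SMe2 should give (1S)-1-(3,5-dimethoxyphenyl)-13-(2-methyl-1,3-dioxolan-2-yl)tridecan-1-ol F3. NBS in MeCN at 0 °C should brominate the ring carbon flanked by the side chain and a methoxy group, as 3,5-dimethoxybenzyl alcohols do, giving (1S)-1-(2-bromo-3,5-dimethoxyphenyl)-13-(2-methyl-1,3-dioxolan-2-yl)tridecan-1-ol F4. Treatment of F4 with n-BuLi (2.2 equiv, THF, −78 °C), then CO2, then warming with aqueous HCl would carboxylate that carbon, close the lactone and cleave the ketal to give 26.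

2. Step 9. The vinyllithium may lose the allylic alkoxide to give an allene, or the oxalate may be attacked twice. The fallback sets out from bromide 14 and comes back at keto ester 17. Nozaki–Hiyama–Kishi coupling of 14 with methyl glyoxylate (CrCl2 in excess, NiCl2 cat., DMF, rt) avoids the lithium reagent and should give methyl (2RS,4S)-2-hydroxy-4-(methoxymethoxy)-3-methylidene-16-(2-methyl-1,3-dioxolan-2-yl)hexadecanoate F5. Dess–Martin oxidation of F5 gives 17.

3. Step 7. Facial selectivity may be poor, which would lower the enantiomeric purity of the only stereocentre. The fallback is a classical resolution; it sets out from bromo enone 12 and comes back at alcohol 13. Luche reduction (NaBH4, CeCl3·7H2O, MeOH, −78 °C) gives racemic 2-bromo-15-(2-methyl-1,3-dioxolan-2-yl)pentadec-1-en-3-ol F6. Esterification with (S)-O-methylmandelic acid (DCC, DMAP, CH2Cl2) gives two diastereomers to be separated by chromatography: (3S)-2-bromo-15-(2-methyl-1,3-dioxolan-2-yl)pentadec-1-en-3-yl (2S)-2-methoxy-2-phenylacetate F7 and its (3R)-epimer, (3R)-2-bromo-15-(2-methyl-1,3-dioxolan-2-yl)pentadec-1-en-3-yl (2S)-2-methoxy-2-phenylacetate F8. Methanolysis of F7 (K2CO3, MeOH) gives 13.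

**Further compounds**
F1 | step 11 | 1-(3,5-dimethoxyphenyl)-13-(2-methyl-1,3-dioxolan-2-yl)tridecan-1-ol (racemic) | COc1cc(OC)cc(C(O)CCCCCCCCCCCCC2(C)OCCO2)c1
F2 | step 11 | 1-(3,5-dimethoxyphenyl)-13-(2-methyl-1,3-dioxolan-2-yl)tridecan-1-one | COc1cc(OC)cc(C(=O)CCCCCCCCCCCCC2(C)OCCO2)c1
F3 | step 11 | (1S)-1-(3,5-dimethoxyphenyl)-13-(2-methyl-1,3-dioxolan-2-yl)tridecan-1-ol | COc1cc(OC)cc([C@H](CCCCCCCCCCCCC2(C)OCCO2)O)c1
F4 | step 11 | (1S)-1-(2-bromo-3,5-dimethoxyphenyl)-13-(2-methyl-1,3-dioxolan-2-yl)tridecan-1-ol | COc1cc(OC)c(Br)c(c1)[C@H](CCCCCCCCCCCCC2(C)OCCO2)O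
F5 | step 9 | methyl (2RS,4S)-2-hydroxy-4-(methoxymethoxy)-3-methylidene-16-(2-methyl-1,3-dioxolan-2-yl)hexadecanoate | C=C([C@H](CCCCCCCCCCCCC1(C)OCCO1)OCOC)C(O)C(=O)OC
F6 | step 7 | 2-bromo-15-(2-methyl-1,3-dioxolan-2-yl)pentadec-1-en-3-ol (racemic) | C=C(Br)C(O)CCCCCCCCCCCCC1(C)OCCO1
F7 | step 7 | (3S)-2-bromo-15-(2-methyl-1,3-dioxolan-2-yl)pentadec-1-en-3-yl (2S)-2-methoxy-2-phenylacetate | C=C(Br)[C@H](CCCCCCCCCCCCC1(C)OCCO1)OC(=O)[C@@H](OC)c2ccccc2
F8 | step 7 | (3R)-2-bromo-15-(2-methyl-1,3-dioxolan-2-yl)pentadec-1-en-3-yl (2S)-2-methoxy-2-phenylacetate | C=C(Br)[C@@H](CCCCCCCCCCCCC1(C)OCCO1)OC(=O)[C@@H](OC)c2ccccc2
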